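Start with what stays in the flask, not what is made.

| flask | substrate | reagent | scavenger | initiator | remark | time |
|---|---|---|---|---|---|---|
| north-east | 2 mM | 2 mM (fed, over 20 s) | 1.3 mM | 10 µM | run made earlier |  |
| south-east | 2 mM | 2 mM (fed, over 20 s) | 3 mM | 10 µM | run made earlier |  |
| flask | 2.0 mM | 2.00 mM (fed, over 20 s) | 2.00 mM | 10 µM |  | 6.0 min |

| run | time / min | substrate / % | target / % |
|---|---|---|---|
| north-east | 0.250 | 78.9 | 21.1 |
| north-east | 0.500 | 61.0 | 38.9 |
| north-east | 0.833 | 43.0 | 58.1 |
| north-east | 1.33 | 25.9 | 76.1 |
| north-east | 2.00 | 11.4 | 88.2 |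
| north-east | 4.00 | 0.2 | 98.6 |
| south-east | 0.250 | 80.1 | 20.4 |
| south-east | 0.500 | 59.7 | 38.5 |
| south-east | 0.833 | 45.2 | 58.9 |
| south-east | 1.33 | 25.7 | 74.4 |
| south-east | 2.00 | 10.8 | 87.4 |
| south-east | 4.00 | 2.8 | 98.0 |

(standard deviation of a reading: 1 percentage point)

- part of the substrate that has reacted at 6.0 min
- share of the unused reagent that is free and not bound as idle adduct, at 6.0 min

- the earlier runs were read with a standard deviation of 1 percentage point
- a reading or a percentage of target counts all its forms, free or not
- the earlier runs do not show how much of reagent is bound; that part of a forecast is a guess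

1. Crude bracket. Substrate left can only shrink, so the 4.00 min reading of 2.8% caps what remains at 6.0 min. At least 97.2% has reacted, within the scatter of 1 percentage point, and the ceiling is 100%.

2. The rule. In both earlier runs, within the scatter, the fraction of substrate left multiplies by the same factor over equal times, as in a pseudo-first-order decay. The constant k, the logarithm of charged over left substrate per minute, is read here at the charges of these runs, substrate 2 mM and reagent 2 mM, which the flask repeats. With [scavenger] at 1.3 mM and 3 mM, the runs read 25.9% and 25.7% at 1.33 min, and the flask's 2.00 mM lies between them.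

3. Tightened bracket. The 4.00 min readings sit too near the scatter for a logarithm. The south-east run gives 0.888 min⁻¹ from its 0.250 min reading and 1.11 min⁻¹ from its 2.00 min reading, taken as the two ends. So the bracket for the flask runs from 99.5% to 99.9% reacted at 6.0 min.

4. Commitment. The mean of the 1.33 min readings gives k = 1.02 min⁻¹, which leaves 0.220%. The readings put no bracket on the free share.

The forecast gives 99.7% reacted, which leaves less substrate than the low end of the bracket and more than the high end, and 30% free (2% to 95%): "The free share is a guess".

The flask gives 99.8% reacted, which leaves less substrate than the low end of the bracket and more than the high end, and 89.7% free.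

    reagent + first chain carrier → target + second chain carrier (k = 1.09 × 10⁸ M⁻¹ s⁻¹)
    reagent + released group ⇌ idle adduct, settled at all times (K = 8300 M⁻¹)
    scavenger + released group → scavenged by-product (k = 534 M⁻¹ s⁻¹)
    initiator → 2 initiating radical (k = 6.47 × 10⁻⁵ s⁻¹)
    2 second chain carrier → ended chains B (k = 4.00 × 10⁸ M⁻¹ s⁻¹)
    crystals ⇌ target, rate k6*(cs6 - [target]) while solid is left; crystals form when [target] > cs6 (solubility = 0.820 mM, k = 3.31 s⁻¹)
    substrate + second chain carrier → released group + first chain carrier (k = 1.37 × 10⁷ M⁻¹ s⁻¹)
    2 first chain carrier → ended chains A (k = 2.00 × 10⁷ M⁻¹ s⁻¹)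
    substrate + initiating radical → capped initiator + first chain carrier (k = 5.34 × 10⁸ M⁻¹ s⁻¹)

The neighbouring flask has [substrate] cut to 0.80 mM, with the other charges held. Carried over unchanged, with reagent now at 2.50 equiv to substrate, the same 1.02 min⁻¹ leaves 0.220% at 6.0 min. That neighbour ends with 0.190% of its substrate left, so 99.8% has reacted, while 60.0% of its reagent remains.

The data were generated by integration for an exercise; scatter was added.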